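**Retrosynthetic overview**
1. Cathafuran C ← MOM removal ← furan ring closed last by Sonogashira coupling/5-endo-dig annulation of aryl alkyne 13 with 4-iodoresorcinol diacetate 15.
2. Alkyne 13 ← aldehyde 12 ← acid 10: the carboxyl carbon becomes C2 of the benzofuran.
3. Acid 10 ← new step: carboxylate-directed Ru-catalysed C–H prenylation of chromene acid 7 at C6, so one carboxyl group places the prenyl and then carries the benzofuran.
4. Chromene 5 ← propargyl-ether Claisen/electrocyclisation on methyl 3,5-dihydroxybenzoate 1.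
5. Ring order: resorcinol benzene ring bought (1) → pyran ring (step 2) → furan ring (step 11, on bought resorcinol 14).

Assumption: the target has no stereocentre and no stereogenic double bond (C2 of the pyran carries two methyls), so "single enantiomer" is read as the single achiral compound drawn.

**Step 1**
Reactants: 1 methyl 3,5-dihydroxybenzoate; 2 3-chloro-3-methylbut-1-yne
Product: 3 methyl 3-hydroxy-5-[(2-methylbut-3-yn-2-yl)oxy]benzoate
Conditions: K2CO3, KI (cat.), CuI (cat.), acetone, 60 °C, sealed; 1 in twofold excess and recovered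
Reagents that add atoms: none
Why: Copper-assisted propargylic O-alkylation (Williamson type) of one of two equivalent phenols, with excess diol holding back the bis-ether.

**Step 2**
Reactants: 3 methyl 3-hydroxy-5-[(2-methylbut-3-yn-2-yl)oxy]benzoate
Product: 5 methyl 7-hydroxy-2,2-dimethyl-2H-chromene-5-carboxylate, via methyl 3,5-dihydroxy-2-(3-methylbuta-1,2-dien-1-yl)benzoate 4 (not isolated)
Conditions: PhNEt2, 180 °C
Reagents that add atoms: none
Why: Aryl propargyl ether Claisen rearrangement, then 1,5-H shift and oxa-6π electrocyclisation; the meta ester directs the shift to the carbon next to it and the meta hydroxyl directs it away from the carbon between the two oxygens, so the pyran ring closes on the ester side.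

**Step 3**
Reactants: 5 methyl 7-hydroxy-2,2-dimethyl-2H-chromene-5-carboxylate
Product: 6 methyl 7-(methoxymethoxy)-2,2-dimethyl-2H-chromene-5-carboxylate
Conditions: MOMCl, K2CO3, acetone, rt
Reagents that add atoms: chloromethyl methyl ether (MOMCl), COCCl
Why: Williamson-type acetal protection of the only phenol with a small, base-stable, potentially coordinating group that suits the later C–H activation.

**Step 4**
Reactants: 6 methyl 7-(methoxymethoxy)-2,2-dimethyl-2H-chromene-5-carboxylate
Product: 7 7-(methoxymethoxy)-2,2-dimethyl-2H-chromene-5-carboxylic acid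
Conditions: LiOH·H2O, THF/MeOH/H2O, 50 °C; then 1 M HCl to pH 4, 0 °C
Reagents that add atoms: lithium hydroxide, [Li+].[OH-]
Why: Saponification of a mono-ortho-substituted benzoate; the MOM acetal and the chromene are stable to base and to the brief cold pH 4 work-up.

**Step 5**
Reactants: 8 2-methylbut-3-en-2-ol
Product: 9 methyl 2-methylbut-3-en-2-yl carbonate
Conditions: n-BuLi, THF, −78 °C; then ClCO2Me, −78 °C → rt
Reagents that add atoms: methyl chloroformate, COC(=O)Cl
Why: Acylation of the lithium alkoxide of a tertiary allylic alcohol with a chloroformate gives the carbonate without allylic transposition.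

**Step 6**
Reactants: 7 7-(methoxymethoxy)-2,2-dimethyl-2H-chromene-5-carboxylic acid; 9 methyl 2-methylbut-3-en-2-yl carbonate
Product: 10 7-(methoxymethoxy)-2,2-dimethyl-6-(3-methylbut-2-en-1-yl)-2H-chromene-5-carboxylic acid
Conditions: [Ru(p-cymene)Cl2]2 (5 mol %), K3PO4 (30 mol %), 9 (1.5 equiv), MeCN, 60 °C; pH 4 work-up
Reagents that add atoms: none
Why: Proposed new method: carboxylate-directed Ru(II) ortho-C–H prenylation, in which the bound carboxylate of 7 delivers Ru to the only free ortho C–H (C6, since C4a is substituted) by base-assisted ruthenation helped by the flanking MOM oxygen, the vinyl group of 9 inserts 1,2 with the aryl going to the terminal CH2, and β-oxygen elimination of methyl carbonate (lost as CO2 and MeOH, which returns the base) can only give the linear ArCH2CH=CMe2 unit, so ring position and prenyl connectivity are both fixed by mechanism; the closest known reaction type is carboxylate-directed Ru(II) ortho-C–H allylation of benzoic acids with simple allylic acetates by insertion/β-O elimination, and what is new is a 1,1-dimethylallyl carbonate as prenyl donor at a C–H flanked on both sides on a 2H-chromene acid.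

**Step 7**
Reactants: 10 7-(methoxymethoxy)-2,2-dimethyl-6-(3-methylbut-2-en-1-yl)-2H-chromene-5-carboxylic acid
Product: 11 [7-(methoxymethoxy)-2,2-dimethyl-6-(3-methylbut-2-en-1-yl)-2H-chromen-5-yl]methanol
Conditions: LiAlH4, THF, 0 → 60 °C; H2O quench
Reagents that add atoms: none
Why: Hydride reduction of a hindered benzoic acid to the benzyl alcohol; the isolated alkenes, the chromene and the MOM ether are inert to LiAlH4.

**Step 8**
Reactants: 11 [7-(methoxymethoxy)-2,2-dimethyl-6-(3-methylbut-2-en-1-yl)-2H-chromen-5-yl]methanol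
Product: 12 7-(methoxymethoxy)-2,2-dimethyl-6-(3-methylbut-2-en-1-yl)-2H-chromene-5-carbaldehyde
Conditions: Dess–Martin periodinane, CH2Cl2, 0 °C → rt
Reagents that add atoms: none
Why: Dess–Martin oxidation of a primary benzylic alcohol stops at the aldehyde and does not touch the alkenes.

**Step 9**
Reactants: 12 7-(methoxymethoxy)-2,2-dimethyl-6-(3-methylbut-2-en-1-yl)-2H-chromene-5-carbaldehyde
Product: 13 5-ethynyl-7-(methoxymethoxy)-2,2-dimethyl-6-(3-methylbut-2-en-1-yl)-2H-chromene
Conditions: Ohira–Bestmann reagent, K2CO3, MeOH, 0 °C → rt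
Reagents that add atoms: dimethyl (1-diazo-2-oxopropyl)phosphonate (Ohira–Bestmann reagent), COP(=O)(OC)C(=[N+]=[N-])C(C)=O
Why: Seyferth–Gilbert homologation (Ohira–Bestmann variant) turns the non-enolisable aldehyde into the terminal alkyne under mild base.

**Step 10**
Reactants: 14 4-iodobenzene-1,3-diol
Product: 15 4-iodo-1,3-phenylene diacetate
Conditions: Ac2O, pyridine, DMAP (cat.), CH2Cl2, rt
Reagents that add atoms: acetic anhydride, CC(=O)OC(C)=O
Why: Exhaustive acetylation masks both phenols, which makes the iodide less electron-rich for oxidative addition and avoids phenol oxidation during coupling.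

**Step 11**
Reactants: 13 5-ethynyl-7-(methoxymethoxy)-2,2-dimethyl-6-(3-methylbut-2-en-1-yl)-2H-chromene; 15 4-iodo-1,3-phenylene diacetate
Product: 18 2-[7-(methoxymethoxy)-2,2-dimethyl-6-(3-methylbut-2-en-1-yl)-2H-chromen-5-yl]-1-benzofuran-6-ol, via 4-{[7-(methoxymethoxy)-2,2-dimethyl-6-(3-methylbut-2-en-1-yl)-2H-chromen-5-yl]ethynyl}-1,3-phenylene diacetate 16 (not isolated), via 4-{[7-(methoxymethoxy)-2,2-dimethyl-6-(3-methylbut-2-en-1-yl)-2H-chromen-5-yl]ethynyl}benzene-1,3-diol 17 (not isolated)
Conditions: Pd(PPh3)2Cl2 (5 mol %), CuI (10 mol %), Et3N, DMF, 60 °C, Ar; then K2CO3, MeOH, 65 °C, same pot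
Reagents that add atoms: none
Why: Sonogashira coupling keeps the bond-forming site one alkyne unit away from the two ortho substituents, and after methanolysis of the acetates the ortho phenoxide closes 5-endo-dig (base/Cu-assisted hydroalkoxylation) to the 2-arylbenzofuran with the remaining hydroxyl at C6.

**Step 12**
Reactants: 18 2-[7-(methoxymethoxy)-2,2-dimethyl-6-(3-methylbut-2-en-1-yl)-2H-chromen-5-yl]-1-benzofuran-6-ol
Product: 19 cathafuran C, 5-(6-hydroxy-1-benzofuran-2-yl)-2,2-dimethyl-6-(3-methylbut-2-en-1-yl)-2H-chromen-7-ol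
Conditions: HCl (1 M, from AcCl), MeOH/THF, rt → 40 °C
Reagents that add atoms: none
Why: Acid-catalysed acetal exchange of the aryl MOM ether with methanol under dilute, mild conditions chosen to stay below the threshold for prenyl-to-chroman cyclisation.

**Compound list**
1 | methyl 3,5-dihydroxybenzoate | COC(=O)c1cc(O)cc(O)c1 | starting material
2 | 3-chloro-3-methylbut-1-yne | CC(C)(Cl)C#C | starting material
3 | methyl 3-hydroxy-5-[(2-methylbut-3-yn-2-yl)oxy]benzoate | COC(=O)c1cc(O)cc(OC(C)(C)C#C)c1 | intermediate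
4 | methyl 3,5-dihydroxy-2-(3-methylbuta-1,2-dien-1-yl)benzoate | COC(=O)c1cc(O)cc(O)c1C=C=C(C)C | intermediate
5 | methyl 7-hydroxy-2,2-dimethyl-2H-chromene-5-carboxylate | COC(=O)c1cc(O)cc2OC(C)(C)C=Cc12 | intermediate
6 | methyl 7-(methoxymethoxy)-2,2-dimethyl-2H-chromene-5-carboxylate | COC(=O)c1cc(OCOC)cc2OC(C)(C)C=Cc12 | intermediate
7 | 7-(methoxymethoxy)-2,2-dimethyl-2H-chromene-5-carboxylic acid | OC(=O)c1cc(OCOC)cc2OC(C)(C)C=Cc12 | intermediate
8 | 2-methylbut-3-en-2-ol | CC(C)(O)C=C | starting material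
9 | methyl 2-methylbut-3-en-2-yl carbonate | COC(=O)OC(C)(C)C=C | intermediate
10 | 7-(methoxymethoxy)-2,2-dimethyl-6-(3-methylbut-2-en-1-yl)-2H-chromene-5-carboxylic acid | OC(=O)c1c(CC=C(C)C)c(OCOC)cc2OC(C)(C)C=Cc12 | intermediate
11 | [7-(methoxymethoxy)-2,2-dimethyl-6-(3-methylbut-2-en-1-yl)-2H-chromen-5-yl]methanol | OCc1c(CC=C(C)C)c(OCOC)cc2OC(C)(C)C=Cc12 | intermediate
12 | 7-(methoxymethoxy)-2,2-dimethyl-6-(3-methylbut-2-en-1-yl)-2H-chromene-5-carbaldehyde | O=Cc1c(CC=C(C)C)c(OCOC)cc2OC(C)(C)C=Cc12 | intermediate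
13 | 5-ethynyl-7-(methoxymethoxy)-2,2-dimethyl-6-(3-methylbut-2-en-1-yl)-2H-chromene | C#Cc1c(CC=C(C)C)c(OCOC)cc2OC(C)(C)C=Cc12 | intermediate
14 | 4-iodobenzene-1,3-diol | Oc1ccc(I)c(O)c1 | starting material
15 | 4-iodo-1,3-phenylene diacetate | CC(=O)Oc1ccc(I)c(OC(C)=O)c1 | intermediate
16 | 4-{[7-(methoxymethoxy)-2,2-dimethyl-6-(3-methylbut-2-en-1-yl)-2H-chromen-5-yl]ethynyl}-1,3-phenylene diacetate | CC(=O)Oc1ccc(C#Cc2c(CC=C(C)C)c(OCOC)cc3OC(C)(C)C=Cc23)c(OC(C)=O)c1 | intermediate
17 | 4-{[7-(methoxymethoxy)-2,2-dimethyl-6-(3-methylbut-2-en-1-yl)-2H-chromen-5-yl]ethynyl}benzene-1,3-diol | Oc1ccc(C#Cc2c(CC=C(C)C)c(OCOC)cc3OC(C)(C)C=Cc23)c(O)c1 | intermediate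
18 | 2-[7-(methoxymethoxy)-2,2-dimethyl-6-(3-methylbut-2-en-1-yl)-2H-chromen-5-yl]-1-benzofuran-6-ol | COCOc1cc2OC(C)(C)C=Cc2c(-c2cc3ccc(O)cc3o2)c1CC=C(C)C | intermediate
19 | cathafuran C, 5-(6-hydroxy-1-benzofuran-2-yl)-2,2-dimethyl-6-(3-methylbut-2-en-1-yl)-2H-chromen-7-ol | CC(C)=CCc1c(O)cc2c(c1-c1cc3ccc(O)cc3o1)C=CC(C)(C)O2 | target

**Totals**
Total step count: 12. Longest linear sequence: 10 steps (1 → 19 through steps 1–4, 6–9, 11 and 12); steps 5 and 10 make the two side partners.

**Three steps most likely to fail**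

Step 6 (the proposed new C–H prenylation). The C6–H is flanked on both sides, and the vinylic C4–H sits in a peri-like position where the carboxylate could also direct metalation. Insertion of a 1,1-disubstituted allylic carbonate into an aryl–Ru bond at such a site is untested. The fallback uses known chemistry, sets out from 5 and comes back at 11. Phenol 5 is O-alkylated at the tertiary terminus with carbonate 9 under Pd(PPh3)4 (THF, 0 °C → rt, decarboxylative Tsuji–Trost etherification) to give methyl 2,2-dimethyl-7-[(2-methylbut-3-en-2-yl)oxy]-2H-chromene-5-carboxylate F5. Heating (PhNEt2, 120 °C) brings about the aromatic Claisen rearrangement to methyl 7-hydroxy-2,2-dimethyl-6-(3-methylbut-2-en-1-yl)-2H-chromene-5-carboxylate F6. The meta ester and the meta ring oxygen both bias migration to C6, and any C8 isomer is removed by chromatography. MOMCl/K2CO3 then gives methyl 7-(methoxymethoxy)-2,2-dimethyl-6-(3-methylbut-2-en-1-yl)-2H-chromene-5-carboxylate F7, and LiAlH4 (THF, 0 °C) reduces F7 to alcohol 11.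

Step 2 (regiochemistry of the chromene closure). The substituent effects favour closure next to the ester, but the other isomer (ring closed between the two oxygens) may form in a significant amount. The fallback fixes the position with a halogen, sets out from 1 and comes back at 5. Diol 1 is bis-protected (MOMCl, K2CO3, acetone) to methyl 3,5-bis(methoxymethoxy)benzoate F1. NBS (MeCN, 0 °C) brominates para to one MOM ether and ortho to the ester to give methyl 2-bromo-3,5-bis(methoxymethoxy)benzoate F2. Copper-free Sonogashira coupling with 2-methylbut-3-yn-2-ol (PdCl2(MeCN)2, XPhos, Cs2CO3, MeCN, 80 °C) gives methyl 2-(3-hydroxy-3-methylbut-1-yn-1-yl)-3,5-bis(methoxymethoxy)benzoate F3. Lindlar semi-hydrogenation (H2, Pd/CaCO3–Pb, quinoline, EtOAc) gives methyl 2-[(1Z)-3-hydroxy-3-methylbut-1-en-1-yl]-3,5-bis(methoxymethoxy)benzoate F4. HCl in MeOH (50 °C) removes both MOM groups, and the phenol next to the side chain closes onto the tertiary allylic cation (cyclodehydration) to give chromene 5, with the pyran ring necessarily on the ester side.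

Step 12 (acidic MOM removal beside a prenyl group). The freed C7 phenol can add to the adjacent prenyl alkene under acid to give a chroman. The fallback avoids Brønsted acid altogether, sets out from 18 and comes back at 19. Treating 18 with TESOTf/2,2′-bipyridyl (CH2Cl2, 0 °C → rt) exchanges the aryl MOM ether for a silyl ether and silylates the free benzofuranol. This gives triethyl({2-[2,2-dimethyl-6-(3-methylbut-2-en-1-yl)-7-(triethylsilyloxy)-2H-chromen-5-yl]-1-benzofuran-6-yl}oxy)silane F8. TBAF (THF, 0 °C) then frees both phenols to give 19.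

**Further compounds**
F1 | step 2 | methyl 3,5-bis(methoxymethoxy)benzoate | COC(=O)c1cc(OCOC)cc(OCOC)c1
F2 | step 2 | methyl 2-bromo-3,5-bis(methoxymethoxy)benzoate | COC(=O)c1cc(OCOC)cc(OCOC)c1Br
F3 | step 2 | methyl 2-(3-hydroxy-3-methylbut-1-yn-1-yl)-3,5-bis(methoxymethoxy)benzoate | COC(=O)c1cc(OCOC)cc(OCOC)c1C#CC(C)(C)O
F4 | step 2 | methyl 2-[(1Z)-3-hydroxy-3-methylbut-1-en-1-yl]-3,5-bis(methoxymethoxy)benzoate | COC(=O)c1cc(OCOC)cc(OCOC)c1/C=C\C(C)(C)O
F5 | step 6 | methyl 2,2-dimethyl-7-[(2-methylbut-3-en-2-yl)oxy]-2H-chromene-5-carboxylate | COC(=O)c1cc(OC(C)(C)C=C)cc2OC(C)(C)C=Cc12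
F6 | step 6 | methyl 7-hydroxy-2,2-dimethyl-6-(3-methylbut-2-en-1-yl)-2H-chromene-5-carboxylate | COC(=O)c1c(CC=C(C)C)c(O)cc2OC(C)(C)C=Cc12
F7 | step 6 | methyl 7-(methoxymethoxy)-2,2-dimethyl-6-(3-methylbut-2-en-1-yl)-2H-chromene-5-carboxylate | COC(=O)c1c(CC=C(C)C)c(OCOC)cc2OC(C)(C)C=Cc12
F8 | step 12 | triethyl({2-[2,2-dimethyl-6-(3-methylbut-2-en-1-yl)-7-(triethylsilyloxy)-2H-chromen-5-yl]-1-benzofuran-6-yl}oxy)silane | CC[Si](CC)(CC)Oc1cc2OC(C)(C)C=Cc2c(-c2cc3ccc(O[Si](CC)(CC)CC)cc3o2)c1CC=C(C)C
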